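**Strategy**

The side chain is cut between the vinylic CH of the (E)-C(CH3)=CH alkene and the first CH2 of the two-carbon tether to C2 of the chromene ring. Neither fragment carries this alkene: its two carbons are a terminal alkyne in a diynol that already holds the carbinol carbon of the butenolide ring and the homoprenyl chain. In one operation the alkyne, a methyl group from AlMe3 and the chromene alkyl iodide are joined (zirconium-catalysed syn-methylalumination, transmetalation to zinc, palladium-catalysed alkylation), forming both C–C bonds of the trisubstituted alkene with its E geometry. The lactone is closed afterwards on the propargylic alcohol.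

Key step: step 10

Assumption: 2-methyl-2-vinyloxirane is used as the racemate (the etherification is a dynamic kinetic process), and the sense of induction in steps 2 and 9 is assigned by analogy with simpler substrates; should either prove opposite, the antipodal ligand or acid is used.

**Route**

Step 1
Reactants: 1 2-methylbenzene-1,4-diol
Product: 2 2-methyl-4-[(triisopropylsilyl)oxy]phenol
Conditions: iPr3SiCl (1.05 equiv), imidazole, DMF, 0 °C
Reagents that add atoms: triisopropylsilyl chloride, CC(C)[Si](Cl)(C(C)C)C(C)C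
Why: The hydroxyl meta to the methyl group is the less hindered of the two and should be silylated preferentially by the bulky chlorosilane (silyl ether formation).

Step 2
Reactants: 2 2-methyl-4-[(triisopropylsilyl)oxy]phenol; 3 2-methyl-2-vinyloxirane (racemic)
Product: 4 (2S)-2-methyl-2-{2-methyl-4-[(triisopropylsilyl)oxy]phenoxy}but-3-en-1-ol
Conditions: Pd2(dba)3·CHCl3 (1 mol%), (R,R)-DACH-phenyl Trost ligand (3 mol%), CH2Cl2, rt
Reagents that add atoms: none
Why: Zerovalent palladium ionises the vinyl epoxide to a zwitterionic π-allyl complex whose diastereomers interconvert, the phenol protonates the alkoxide and is returned to the adjacent tertiary terminus, and the chiral ligand sets the quaternary carbon as S (Trost dynamic kinetic asymmetric allylic etherification).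

Step 3
Reactants: 4 (2S)-2-methyl-2-{2-methyl-4-[(triisopropylsilyl)oxy]phenoxy}but-3-en-1-ol
Product: 5 (2S)-2-methyl-2-{2-methyl-4-[(triisopropylsilyl)oxy]phenoxy}but-3-enal
Conditions: Dess–Martin periodinane, CH2Cl2, 0 °C to rt
Reagents that add atoms: none
Why: Dess–Martin oxidation of the primary alcohol gives an aldehyde with no α-hydrogen, so the stereocenter cannot epimerise.

Step 4
Reactants: 5 (2S)-2-methyl-2-{2-methyl-4-[(triisopropylsilyl)oxy]phenoxy}but-3-enal
Product: 6 triisopropyl(3-methyl-4-{[(3S)-3-methylpent-1-en-4-yn-3-yl]oxy}phenoxy)silane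
Conditions: Me3SiCHN2, LiN(iPr)2, THF, −78 °C to rt
Reagents that add atoms: trimethylsilyldiazomethane, C[Si](C)(C)C=[N+]=[N-]
Why: Colvin homologation: the lithiated diazo compound adds to the aldehyde, Peterson elimination and loss of N2 give an alkylidene carbene, and its 1,2-hydrogen shift delivers the terminal alkyne without touching the quaternary center.

Step 5
Reactants: 6 triisopropyl(3-methyl-4-{[(3S)-3-methylpent-1-en-4-yn-3-yl]oxy}phenoxy)silane
Product: 7 {[(2S)-2-ethenyl-2,8-dimethyl-2H-chromen-6-yl]oxy}triisopropylsilane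
Conditions: Ph3PAuNTf2 (2 mol%), CH2Cl2, rt
Reagents that add atoms: none
Why: Cationic monovalent gold activates the alkyne for 6-endo-dig attack by the only free ortho carbon of the aryl ether (intramolecular hydroarylation), and since the C–O bond at the stereocenter is not broken the configuration should be kept.

Step 6
Reactants: 7 {[(2S)-2-ethenyl-2,8-dimethyl-2H-chromen-6-yl]oxy}triisopropylsilane
Product: 9 {[(2S)-2-(2-iodoethyl)-2,8-dimethyl-2H-chromen-6-yl]oxy}triisopropylsilane, via alkylborane 8 (not isolated)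
Conditions: disiamylborane (from BH3·SMe2 and 2-methylbut-2-ene), THF, 0 °C; then I2, NaOMe, MeOH, 0 °C
Reagents that add atoms: iodine, II
Why: The hindered borane adds only to the monosubstituted alkene with boron at the terminal carbon, leaving the conjugated ring alkene, and base-induced iodinolysis of the primary B–C bond gives the iodide (Brown hydroboration–iodination).

Step 7
Reactants: 10 6-methylhept-5-en-2-one
Product: 12 6-methylhept-5-en-1-yne, via enol phosphate 11 (not isolated)
Conditions: LiN(iPr)2 (1.1 equiv), THF, −78 °C; ClP(O)(OEt)2, −78 °C to rt; LiN(iPr)2 (2.3 equiv), −78 °C to rt; aq. NH4Cl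
Reagents that add atoms: none
Why: Kinetic enolisation at the methyl group, O-phosphorylation and base-induced elimination convert the methyl ketone into the terminal alkyne (Negishi enol phosphate protocol).

Step 8
Reactants: 12 6-methylhept-5-en-1-yne
Product: 15 7-methyloct-6-en-2-ynal, via lithium acetylide 13 (not isolated), via lithium hemiaminal alkoxide 14 (not isolated)
Conditions: n-BuLi, THF, −78 °C; DMF, −78 to 0 °C; inverse quench into aq. KH2PO4
Reagents that add atoms: N,N-dimethylformamide, CN(C)C=O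
Why: Formylation of the acetylide with DMF gives a tetrahedral adduct that survives until the buffered inverse quench, which prevents amine addition to the ynal.

Step 9
Reactants: 15 7-methyloct-6-en-2-ynal; 16 allenylboronic acid pinacol ester
Product: 18 (4R)-10-methylundec-9-ene-1,5-diyn-4-ol, via pinacol borate 17 (not isolated)
Conditions: (R)-TRIP phosphoric acid (5 mol%), 4 Å molecular sieves, toluene, −20 °C; aqueous work-up
Reagents that add atoms: none
Why: Chiral phosphoric acid-catalysed allenylboration: the acid binds the boronate oxygen and the formyl hydrogen, and SE2′ transfer through a closed six-membered transition state delivers the propargyl group to the Re face, setting the carbinol carbon as R.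

Step 10
Reactants: 18 (4R)-10-methylundec-9-ene-1,5-diyn-4-ol; 19 trimethylaluminium; 9 {[(2S)-2-(2-iodoethyl)-2,8-dimethyl-2H-chromen-6-yl]oxy}triisopropylsilane
Product: 22 (3E,6R)-1-[(2S)-2,8-dimethyl-6-(triisopropylsilyloxy)-2H-chromen-2-yl]-4,12-dimethyltrideca-3,11-dien-7-yn-6-ol, via alkenylalane 20 (not isolated), via alkenylzinc chloride 21 (not isolated)
Conditions: 19 (2.5 equiv), Cp2ZrCl2 (0.25 equiv), CH2Cl2, 0 °C to rt; volatiles removed in vacuo; ZnCl2, THF, 0 °C; then 9, Pd2(dba)3 (2 mol%), tricyclopentylphosphine (8 mol%), N-methylimidazole, THF/NMP, 60 °C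
Reagents that add atoms: none
Why: After the hydroxyl of 18 is capped as its aluminium alkoxide, the zirconium/aluminium reagent adds methyl and aluminium syn across the terminal alkyne with aluminium at the terminal carbon, so both alkene carbons of the target come from the alkyne and the C-methyl group from 19. After removal of excess 19, ZnCl2 converts the alkenylalane into the alkenylzinc, and zerovalent palladium carrying the bulky electron-rich phosphine inserts into the primary C–I bond of 9, transmetalates and reductively eliminates to form the C(sp2)–C(sp3) bond with retention of alkene geometry. The closest known reactions are the zirconium-catalysed methylalumination of homopropargylic alcohols and the Negishi coupling of alkenylzinc halides with unactivated primary alkyl iodides. No ring is closed and no stereocenter is formed; the E geometry follows from syn-carbometalation and stereoretentive coupling, and both existing stereocenters are remote from the reacting atoms. The step needs the terminal alkyne to react in preference to the internal one (terminal alkynes are carbometalated far faster), regiocontrol in the carbometalation, and suppression of β-hydride elimination, which the phosphine and N-methylimidazole are expected to secure; the mixture is kept at or below rt before transmetalation to avoid chelation-driven E-to-Z isomerisation of the alkenylalane.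

Step 11
Reactants: 22 (3E,6R)-1-[(2S)-2,8-dimethyl-6-(triisopropylsilyloxy)-2H-chromen-2-yl]-4,12-dimethyltrideca-3,11-dien-7-yn-6-ol
Product: 24 (3E,6R,7Z)-1-[(2S)-2,8-dimethyl-6-(triisopropylsilyloxy)-2H-chromen-2-yl]-8-iodo-4,12-dimethyltrideca-3,7,11-trien-6-ol, via sodium vinylalanate 23 (not isolated)
Conditions: NaAlH2(OCH2CH2OMe)2, THF, 0 °C to rt; EtOAc; then I2, THF, −78 °C
Reagents that add atoms: iodine, II
Why: The aluminium alkoxide delivers hydride to the proximal alkyne carbon (trans-hydroalumination of a propargylic alcohol), and iodine cleaves the resulting five-membered vinylalanate with retention to the (Z)-γ-iodo allylic alcohol.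

Step 12
Reactants: 24 (3E,6R,7Z)-1-[(2S)-2,8-dimethyl-6-(triisopropylsilyloxy)-2H-chromen-2-yl]-8-iodo-4,12-dimethyltrideca-3,7,11-trien-6-ol
Product: 25 (5R)-5-{(2E)-5-[(2S)-2,8-dimethyl-6-(triisopropylsilyloxy)-2H-chromen-2-yl]-2-methylpent-2-en-1-yl}-3-(4-methylpent-3-en-1-yl)furan-2(5H)-one
Conditions: PdCl2(PPh3)2 (5 mol%), CO (1 atm), K2CO3, THF, 40 °C
Reagents that add atoms: carbon monoxide, [C-]#[O+]
Why: Oxidative addition of the vinyl iodide to zerovalent palladium formed in situ, CO insertion and capture of the acylpalladium by the cis-disposed hydroxyl close the butenolide without touching the carbinol stereocenter (carbonylative lactonisation).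

Step 13
Reactants: 25 (5R)-5-{(2E)-5-[(2S)-2,8-dimethyl-6-(triisopropylsilyloxy)-2H-chromen-2-yl]-2-methylpent-2-en-1-yl}-3-(4-methylpent-3-en-1-yl)furan-2(5H)-one
Product: 26 tuberatolide B
Conditions: Bu4NF, AcOH (1:1), THF, 0 °C
Reagents that add atoms: none
Why: Buffered fluoride cleaves the aryl silyl ether while the acetic acid keeps the medium non-basic, which protects the γ-stereocenter of the butenolide (desilylation).

**Compound list**

1 | 2-methylbenzene-1,4-diol | Cc1cc(O)ccc1O | starting material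
2 | 2-methyl-4-[(triisopropylsilyl)oxy]phenol | Cc1cc(O[Si](C(C)C)(C(C)C)C(C)C)ccc1O | intermediate
3 | 2-methyl-2-vinyloxirane (racemic) | CC1(C=C)CO1 | starting material
4 | (2S)-2-methyl-2-{2-methyl-4-[(triisopropylsilyl)oxy]phenoxy}but-3-en-1-ol | C=C[C@@](Oc1ccc(O[Si](C(C)C)(C(C)C)C(C)C)cc1C)(C)CO | intermediate
5 | (2S)-2-methyl-2-{2-methyl-4-[(triisopropylsilyl)oxy]phenoxy}but-3-enal | C=C[C@@](Oc1ccc(O[Si](C(C)C)(C(C)C)C(C)C)cc1C)(C)C=O | intermediate
6 | triisopropyl(3-methyl-4-{[(3S)-3-methylpent-1-en-4-yn-3-yl]oxy}phenoxy)silane | C=C[C@@](Oc1ccc(O[Si](C(C)C)(C(C)C)C(C)C)cc1C)(C)C#C | intermediate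
7 | {[(2S)-2-ethenyl-2,8-dimethyl-2H-chromen-6-yl]oxy}triisopropylsilane | C=C[C@@]1(C)C=Cc2cc(O[Si](C(C)C)(C(C)C)C(C)C)cc(C)c2O1 | intermediate
8 | {2-[(2S)-2,8-dimethyl-6-(triisopropylsilyloxy)-2H-chromen-2-yl]ethyl}bis(3-methylbutan-2-yl)borane (not isolated) | CC(C)C(C)B(CC[C@@]1(C)C=Cc2cc(O[Si](C(C)C)(C(C)C)C(C)C)cc(C)c2O1)C(C)C(C)C | intermediate
9 | {[(2S)-2-(2-iodoethyl)-2,8-dimethyl-2H-chromen-6-yl]oxy}triisopropylsilane | ICC[C@@]1(C)C=Cc2cc(O[Si](C(C)C)(C(C)C)C(C)C)cc(C)c2O1 | intermediate
10 | 6-methylhept-5-en-2-one | CC(=O)CCC=C(C)C | starting material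
11 | diethyl 6-methylhepta-1,5-dien-2-yl phosphate (not isolated) | C=C(CCC=C(C)C)OP(=O)(OCC)OCC | intermediate
12 | 6-methylhept-5-en-1-yne | C#CCCC=C(C)C | intermediate
13 | (6-methylhept-5-en-1-yn-1-yl)lithium (not isolated) | [Li]C#CCCC=C(C)C | intermediate
14 | lithium 1-(dimethylamino)-7-methyloct-6-en-2-yn-1-olate (not isolated) | [Li]OC(N(C)C)C#CCCC=C(C)C | intermediate
15 | 7-methyloct-6-en-2-ynal | O=CC#CCCC=C(C)C | intermediate
16 | allenylboronic acid pinacol ester | C=C=CB1OC(C)(C)C(C)(C)O1 | starting material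
17 | 4,4,5,5-tetramethyl-2-{[(4R)-10-methylundec-9-ene-1,5-diyn-4-yl]oxy}-1,3,2-dioxaborolane (not isolated) | CC(C)=CCCC#C[C@@H](CC#C)OB1OC(C)(C)C(C)(C)O1 | intermediate
18 | (4R)-10-methylundec-9-ene-1,5-diyn-4-ol | C#CC[C@@H](O)C#CCCC=C(C)C | intermediate
19 | trimethylaluminium | C[Al](C)C | starting material
20 | [(1E,4R)-4-(dimethylalumanyloxy)-2,10-dimethylundeca-1,9-dien-5-yn-1-yl]dimethylalane (not isolated) | C[Al](C)/C=C(C)/C[C@@H](O[Al](C)C)C#CCCC=C(C)C | intermediate
21 | chloro[(1E,4R)-4-(dimethylalumanyloxy)-2,10-dimethylundeca-1,9-dien-5-yn-1-yl]zinc (not isolated) | Cl[Zn]/C=C(C)/C[C@@H](O[Al](C)C)C#CCCC=C(C)C | intermediate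
22 | (3E,6R)-1-[(2S)-2,8-dimethyl-6-(triisopropylsilyloxy)-2H-chromen-2-yl]-4,12-dimethyltrideca-3,11-dien-7-yn-6-ol | CC(C)=CCCC#C[C@H](O)C/C(C)=C/CC[C@@]1(C)C=Cc2cc(O[Si](C(C)C)(C(C)C)C(C)C)cc(C)c2O1 | intermediate
23 | sodium salt of the cyclic vinylalanate (2,2-bis(2-methoxyethoxy)-2,5-dihydro-1,2-oxaaluminol-2-uide carrying the two side chains; not isolated) | COCCO[Al-]1(OCCOC)O[C@H](C/C(C)=C/CC[C@@]2(C)C=Cc3cc(O[Si](C(C)C)(C(C)C)C(C)C)cc(C)c3O2)C=C1CCC=C(C)C.[Na+] | intermediate
24 | (3E,6R,7Z)-1-[(2S)-2,8-dimethyl-6-(triisopropylsilyloxy)-2H-chromen-2-yl]-8-iodo-4,12-dimethyltrideca-3,7,11-trien-6-ol | CC(C)=CCC/C(I)=C/[C@H](O)C/C(C)=C/CC[C@@]1(C)C=Cc2cc(O[Si](C(C)C)(C(C)C)C(C)C)cc(C)c2O1 | intermediate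
25 | (5R)-5-{(2E)-5-[(2S)-2,8-dimethyl-6-(triisopropylsilyloxy)-2H-chromen-2-yl]-2-methylpent-2-en-1-yl}-3-(4-methylpent-3-en-1-yl)furan-2(5H)-one | CC(C)=CCCC1=C[C@@H](C/C(C)=C/CC[C@@]2(C)C=Cc3cc(O[Si](C(C)C)(C(C)C)C(C)C)cc(C)c3O2)OC1=O | intermediate
26 | tuberatolide B, (5R)-5-{(2E)-5-[(2S)-6-hydroxy-2,8-dimethyl-2H-chromen-2-yl]-2-methylpent-2-en-1-yl}-3-(4-methylpent-3-en-1-yl)furan-2(5H)-one | CC(C)=CCCC1=C[C@@H](C/C(C)=C/CC[C@@]2(C)C=Cc3cc(O)cc(C)c3O2)OC1=O | target

**Step count**

Total: 13 steps. Longest linear sequence: 10 steps (steps 1–6, then 10–13, from 2-methylbenzene-1,4-diol).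

**Steps most likely to fail**

1. Step 10. The alkenyl metal may isomerise from E to Z by chelation to the neighbouring alkoxide at the coupling temperature, residual Al–CH3 groups may transfer methyl to the iodide, and the alkylpalladium intermediate may undergo β-hydride elimination. Fallback with reversed polarity, setting out from 18 and 7 and returning at 22: the methylalumination of 18 (Me3Al, Cp2ZrCl2, CH2Cl2) is quenched with I2 at −30 °C and the product isolated as (1E,4R)-1-iodo-2,10-dimethylundeca-1,9-dien-5-yn-4-ol F1. Vinylchromene 7 is hydroborated with 9-BBN-H (THF, rt) to 9-{2-[(2S)-2,8-dimethyl-6-(triisopropylsilyloxy)-2H-chromen-2-yl]ethyl}-9-borabicyclo[3.3.1]nonane F2, which is coupled in the same flask with F1 (Pd(dppf)Cl2, AsPh3, Cs2CO3, DMF/THF/H2O, rt; B-alkyl Suzuki–Miyaura coupling) to give 22. Step 6 is then not needed.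

2. Step 2. With the ortho-substituted phenol the attack may shift to the primary terminus of the π-allyl complex, the product alcohol may open further epoxide, and facial control at the tertiary carbon may be insufficient. Fallback that takes the stereocenter from a Sharpless epoxidation, setting out from 2 and returning at 9:
   - Commercial (E)-3-methylpent-2-en-4-yn-1-ol (C#C/C(C)=C/CO) is epoxidised (Ti(OiPr)4, L-(+)-diethyl tartrate, t-BuOOH, 4 Å molecular sieves, CH2Cl2, −20 °C) to [(2S,3S)-3-ethynyl-3-methyloxiran-2-yl]methanol F3.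
   - Hydride delivery to C2 (NaAlH2(OCH2CH2OMe)2, THF, 0 °C) gives (3R)-3-methylpent-4-yne-1,3-diol F4.
   - The primary hydroxyl is silylated (t-BuMe2SiCl, imidazole) to (3R)-5-[(tert-butyldimethylsilyl)oxy]-3-methylpent-1-yn-3-ol F5.
   - Ph2PCl, Et3N and DMAP give (3R)-5-[(tert-butyldimethylsilyl)oxy]-3-methylpent-1-yn-3-yl diphenylphosphinite F6.
   - F6, phenol 2 and 2,6-dimethyl-1,4-benzoquinone (CH2Cl2, rt to 40 °C; Mukaiyama oxidation–reduction condensation, inversion at the tertiary carbon) give tert-butyl{[(3S)-3-methyl-3-{2-methyl-4-[(triisopropylsilyl)oxy]phenoxy}pent-4-yn-1-yl]oxy}dimethylsilane F7.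
   - Gold-catalysed hydroarylation as in step 5 gives tert-butyl{2-[(2S)-2,8-dimethyl-6-(triisopropylsilyloxy)-2H-chromen-2-yl]ethoxy}dimethylsilane F8.
   - Pyridinium p-toluenesulfonate in MeOH removes only the alkyl silyl ether to give 2-[(2S)-2,8-dimethyl-6-(triisopropylsilyloxy)-2H-chromen-2-yl]ethanol F9, and I2, PPh3 and imidazole give 9.

3. Step 5. The tertiary C–O bond is both allylic and propargylic and may ionise under the cationic gold catalyst or adventitious acid (loss of enantiopurity, elimination); 5-exo closure or enyne cycloisomerisation may also compete. Fallback that closes the chromene by ring-closing metathesis, setting out from 2 and 3 and returning at 7: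
   - Ortho-formylation of 2 (MgCl2, Et3N, paraformaldehyde, MeCN, reflux) gives 2-hydroxy-3-methyl-5-[(triisopropylsilyl)oxy]benzaldehyde F10.
   - Wittig methylenation (Ph3PCH3Br, KOtBu, THF) gives 2-ethenyl-6-methyl-4-[(triisopropylsilyl)oxy]phenol F11.
   - Allylic etherification with 3 as in step 2, but with the antipodal ligand, gives (2R)-2-{2-ethenyl-6-methyl-4-[(triisopropylsilyl)oxy]phenoxy}-2-methylbut-3-en-1-ol F12.
   - Second-generation Grubbs catalyst (CH2Cl2, 40 °C) closes the ring to [(2R)-2,8-dimethyl-6-(triisopropylsilyloxy)-2H-chromen-2-yl]methanol F13.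
   - Dess–Martin oxidation gives (2R)-2,8-dimethyl-6-(triisopropylsilyloxy)-2H-chromene-2-carbaldehyde F14, and a second Wittig methylenation gives 7.

Further compounds
F1 | step 10 | (1E,4R)-1-iodo-2,10-dimethylundeca-1,9-dien-5-yn-4-ol | I/C=C(C)/C[C@@H](O)C#CCCC=C(C)C
F2 | step 10 | 9-{2-[(2S)-2,8-dimethyl-6-(triisopropylsilyloxy)-2H-chromen-2-yl]ethyl}-9-borabicyclo[3.3.1]nonane | C1CC2CCCC(C1)B2CC[C@@]3(C)C=Cc4cc(O[Si](C(C)C)(C(C)C)C(C)C)cc(C)c4O3
F3 | step 2 | [(2S,3S)-3-ethynyl-3-methyloxiran-2-yl]methanol | OC[C@@H]1O[C@@]1(C)C#C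
F4 | step 2 | (3R)-3-methylpent-4-yne-1,3-diol | OCC[C@](O)(C)C#C
F5 | step 2 | (3R)-5-[(tert-butyldimethylsilyl)oxy]-3-methylpent-1-yn-3-ol | CC(C)(C)[Si](C)(C)OCC[C@](O)(C)C#C
F6 | step 2 | (3R)-5-[(tert-butyldimethylsilyl)oxy]-3-methylpent-1-yn-3-yl diphenylphosphinite | CC(C)(C)[Si](C)(C)OCC[C@](OP(c1ccccc1)c1ccccc1)(C)C#C
F7 | step 2 | tert-butyl{[(3S)-3-methyl-3-{2-methyl-4-[(triisopropylsilyl)oxy]phenoxy}pent-4-yn-1-yl]oxy}dimethylsilane | CC(C)(C)[Si](C)(C)OCC[C@@](Oc1ccc(O[Si](C(C)C)(C(C)C)C(C)C)cc1C)(C)C#C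
F8 | step 2 | tert-butyl{2-[(2S)-2,8-dimethyl-6-(triisopropylsilyloxy)-2H-chromen-2-yl]ethoxy}dimethylsilane | CC(C)(C)[Si](C)(C)OCC[C@@]1(C)C=Cc2cc(O[Si](C(C)C)(C(C)C)C(C)C)cc(C)c2O1
F9 | step 2 | 2-[(2S)-2,8-dimethyl-6-(triisopropylsilyloxy)-2H-chromen-2-yl]ethanol | OCC[C@@]1(C)C=Cc2cc(O[Si](C(C)C)(C(C)C)C(C)C)cc(C)c2O1
F10 | step 5 | 2-hydroxy-3-methyl-5-[(triisopropylsilyl)oxy]benzaldehyde | O=Cc1cc(O[Si](C(C)C)(C(C)C)C(C)C)cc(C)c1O
F11 | step 5 | 2-ethenyl-6-methyl-4-[(triisopropylsilyl)oxy]phenol | C=Cc1cc(O[Si](C(C)C)(C(C)C)C(C)C)cc(C)c1O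
F12 | step 5 | (2R)-2-{2-ethenyl-6-methyl-4-[(triisopropylsilyl)oxy]phenoxy}-2-methylbut-3-en-1-ol | OC[C@@](Oc1c(C=C)cc(O[Si](C(C)C)(C(C)C)C(C)C)cc1C)(C)C=C
F13 | step 5 | [(2R)-2,8-dimethyl-6-(triisopropylsilyloxy)-2H-chromen-2-yl]methanol | OC[C@@]1(C)C=Cc2cc(O[Si](C(C)C)(C(C)C)C(C)C)cc(C)c2O1
F14 | step 5 | (2R)-2,8-dimethyl-6-(triisopropylsilyloxy)-2H-chromene-2-carbaldehyde | O=C[C@@]1(C)C=Cc2cc(O[Si](C(C)C)(C(C)C)C(C)C)cc(C)c2O1
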